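Numbering used throughout: C1 = aryl-bearing CH; C2 and C3 = the CH carbons that carry the hydroxymethyl carbons C9 and C9'; C4 = benzylic CH2; C4a and C8a = ring-fusion carbons next to C4 and C1; C5–C8 = the other carbons of arene ring A (OMe on C6, OH on C7); ring B = the carbocycle C1–C4/C4a/C8a.

Compound numbers: 1 homovanillic acid; 2 benzyl bromide; 3 benzyl ester/benzyl ether; 4 N,O-dimethylhydroxylamine hydrochloride; 5 Weinreb amide; 6 vinylmagnesium bromide; 7 aryl vinyl ketone; 8 triisopropylsilyl triflate; 9 silyloxydiene; 10 dimethyl fumarate; 11 cycloadduct diester; 12 diol; 13 bis(benzyl ether) silyl enol ether; 14 3,3-dimethoxybutan-2-one; 15 3-methoxybut-3-en-2-one; 16 1,5-diketone; 17 ketol; 18 methoxy enone; 19 selenide; 20 selenoxide; 21 dienone; 22 tribenzylated phenol; 23 (+)-isolariciresinol.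

## Analysis of the target

(+)-Isolariciresinol (23) is a 1-aryltetralin lignan: a guaiacol ring A (C4a, C5–C8, C8a) is fused to a saturated ring B that carries a second guaiacyl ring on C1 and hydroxymethyl groups on C2 and C3. The three stereocentres are contiguous, C1 (S), C2 (R) and C3 (R), and all-trans, so the three ring-B substituents can all be equatorial; this is the thermodynamically preferred arrangement. The sensitive sites are the two electron-rich free phenols and the C1–H bond, which is doubly benzylic between two para-oxygenated rings and therefore prone to hydride abstraction by quinone oxidants and to ionisation under acid. The 1,4-diol can also close to a tetrahydrofuran under strong acid. The synthesis is hard for two reasons: three adjacent carbon stereocentres must be set in absolute terms without a heteroatom handle in ring B, and the OH/OMe pattern of ring A must be placed regiochemically although it differs from that of the pendant ring only by position. The strategy rests on ring A being an ortho-methoxyphenol fused through C4a–C8a. C8a and C4a can be the carbonyl and α-carbon of a cyclohexanone (ring B), and C5–C8 can come from a four-carbon enone in which the C7 oxygen is the ketone and the C6 oxygen is an enol-ether methoxyl, which is reagent 15. Ring B without ring A is then a cyclohexanone holding C1–C3, a pattern that one Diels–Alder reaction with an E-dienophile can deliver with the C2/C3 trans relation.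

## Retrosynthetic reasoning

23 ⇐ 22. The three O–benzyl bonds are cut last. Both phenols and both primary alcohols stay masked through the Lewis acidic, basic and oxidative steps, and one hydrogenolysis releases all of them without touching the C1 diarylmethine.

22 ⇐ 18. Ring A is traced back to the cyclohexenone 18 by adding two hydrogens (C5–H and C6–H). The forward step has to dehydrogenate across C5–C6 so that the dienone 21 can tautomerise to the phenol. It must do so without a hydride-abstracting oxidant, because C1–H and the benzyl ethers are hydride-labile. Selenide 19 and selenoxide 20 are the carriers.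

18 ⇐ 13 + 15. Ring A is cut at C4a–C5 and at C8–C8a. These are the only two cuts that leave the ring-fusion carbons as the α-carbon and carbonyl carbon of a cyclohexanone and put both ring-A oxygens into one small reagent. Any other pair of cuts would separate the C6 and C7 oxygens or require an aryl piece already differentiated. The gain is that the OH/OMe regiochemistry needs no late differentiation and that the precursor is monocyclic. The forward reaction has to form the C–C bond at C4a and not at the more acidic benzylic C1, which is why the nucleophile is the regiodefined silyl enol ether 13 and not the free ketone. It then has to condense the methyl ketone onto C8a through 16 and 17.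

13 ⇐ 12 ⇐ 11. The two benzyl ethers are traced back to ester carbons. Ether oxygens are chosen for the key step because they are inert to base, so C2 and C3 are no longer α to carbonyl groups when the annulation is run. The forward steps, a hydride reduction and an etherification with 2, must leave the silyl enol ether untouched.

11 ⇐ 9 + 10. Ring B is cut at C1–C2 and C3–C4, a Diels–Alder disconnection. It is made here because the diene 9 then delivers the enol ether double bond exactly between C8a and C4a, and the E geometry of 10 delivers the C2/C3 trans relation. A chiral Lewis acid has to choose the face of 10. C1 need not be controlled rigorously, since it becomes epimerisable in the key step.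

9 ⇐ 7 ⇐ 5 ⇐ 3 ⇐ 1. The O–Si bond is cut back to the vinyl ketone 7 (silylation with 8 at the only enolisable position). The vinyl–carbonyl bond is cut back to the Weinreb amide 5 and 6, the amide back to ester 3 and 4, and the two O–benzyl bonds back to 1 and 2.

15 ⇐ 14. The enol ether is traced back to the ketal by addition of methanol; the forward step is an acid-catalysed elimination that can occur in one direction only.

## Alternatives that were turned down

Alternative 1: The disconnection cuts C2–C3 and C1–C8a, so that ring B and a lactone fused across C2–C3 open to the acyclic mixed malonate A1. A1 carries an 8-phenylmenthyl ester (using the auxiliary enantiomer that gives the drawn configuration of A2), the cinnamyl ester of the pendant-aryl allylic alcohol, and the ring-A benzyl group on the central carbon. In the forward key step Mn(OAc)3 oxidises the malonate C–H to the C3 radical, which closes 5-exo onto the alkene (C2–C3, lactone). Cu(OAc)2 oxidises the resulting C1 benzylic radical, and ring A captures the cation para to its methoxyl (C1–C8a) to give the lactone A2.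
- For: two rings and two C–C bonds form in one step from a precursor assembled by esterification and malonate alkylation. Both arenes are bought with their oxygen pattern in place. On that point the alternative is stronger than the chosen route, which spends two operations building and aromatising ring A.
- Against: A2 is not at the substitution level of the target. C3 is quaternary with two carboxyl carbons, so one must be excised, and the C3–H centre that results is set by protonation or equilibration, not by the cascade. The target needs C2/C3 trans, whereas the lactone is cis-fused. The absolute configuration depends on a stoichiometric, costly auxiliary biasing a radical cyclisation, and stoichiometric trivalent manganese and divalent copper act in the presence of two electron-rich arenes.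
- Comparison: the chosen route sets C2/C3 trans directly from alkene geometry, sets the absolute configuration catalytically, and removes no carbon.

Alternative 2: The disconnection cuts C2–C9 and C3–C9', tracing both one-carbon arms to the C2=C3 alkene of the (S)-1-aryl-1,4-dihydronaphthalene A3. In the forward key step dichloroketene A4, generated by zinc–copper dechlorination of its acid chloride precursor, adds [2+2] across C2=C3 anti to the aryl group to give the cis-fused dichlorocyclobutanone A5.
- For: both arms arrive in one step, and the orientation of the ketene does not matter because both carbons end as CH2OH. Ring A is again bought. In step count from the bicyclic core to the two arms this is at least as short as the chosen route.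
- Against: the cycloaddition is suprafacial, so A5 has C2/C3 cis. The target needs trans, which demands ring cleavage between C9 and C9' (a Baeyer–Villiger reaction would break a ring–arm bond instead) and then epimerisation at an ester or aldehyde stage. A3 is a 1,4-dihydronaphthalene that slips into conjugation or aromatises readily. Its single stereocentre must carry all absolute information and has to be made enantiopure by a separate, unsolved step.
- Comparison: the chosen route obtains the trans relation and the absolute configuration in the same cycloaddition and never handles an oxidation-prone dihydronaphthalene.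

Alternative 3: The disconnection cuts C1–C2 only, giving the lactol A6, in which ring A carries the diarylcarbinol (future C1) ortho to the side chain that holds C3 and the masked C2 aldehyde. In the forward key step a secondary amine and a Brønsted acid form the C2 enamine from the open aldehyde and ionise the carbinol to a benzhydryl cation stabilised by two para-oxygenated rings. The enamine attacks the cation and closes ring B as the tetralin lactol A7.
- For: the cation is ideally stabilised, the reaction type is mild and catalytic, and both arenes are purchased. A7 needs only a hydride reduction and a hydrogenolysis to reach the target. The endgame is shorter than that of the chosen route, and on convergence it is at least equal.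
- Against: C3 must be installed enantiopure beforehand in a separate asymmetric step. A6 requires an ortho-functionalised ring A, built in a longer linear sequence. The lactol keeps the concentration of free aldehyde, and hence enamine, low. The cation can be taken by the hydroxyl oxygens instead of carbon. C1 and C2 depend on 1,2-induction from C3.
- Comparison: the chosen route offers instead one catalytic step that fixes all ring-B stereochemistry (with thermodynamic correction at C1) and a ring-A oxygen pattern dictated by a reagent and not by the synthesis of a tetrasubstituted arene.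

Key step: step 9

Assumption: the (R)-configured oxazaborolidinium catalyst is taken to send the diene to the re,re face of dimethyl fumarate, the face it selects on acrylate esters; if the adduct proves antipodal, the (S)-catalyst is used and nothing else changes.

## Route

Step 1
Reactants: 1 homovanillic acid; 2 benzyl bromide
Product: 3 benzyl 2-[4-(benzyloxy)-3-methoxyphenyl]acetate
Conditions: BnBr (2.3 equiv), K2CO3, DMF, 60 °C
Reagents that add atoms: benzyl bromide, BrCc1ccccc1
Why: Williamson etherification of the phenoxide and SN2 alkylation of the carboxylate take place in one pot; the benzyl ester is only a carrier for step 2, while the aryl benzyl ether stays to the end.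

Step 2
Reactants: 3 benzyl ester; 4 N,O-dimethylhydroxylamine hydrochloride
Product: 5 2-[4-(benzyloxy)-3-methoxyphenyl]-N-methoxy-N-methylacetamide
Conditions: MeNH(OMe)·HCl, iPrMgCl, THF, −20 → 0 °C
Reagents that add atoms: N,O-dimethylhydroxylamine hydrochloride, CNOC.Cl
Why: Aminolysis of the ester by the chloromagnesium amide formed in the flask (Weinreb amide synthesis from esters); at −20 °C addition of the amide to the ester should outrun enolisation of the arylacetate.

Step 3
Reactants: 5 Weinreb amide; 6 vinylmagnesium bromide
Product: 7 1-[4-(benzyloxy)-3-methoxyphenyl]but-3-en-2-one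
Conditions: CH2=CHMgBr, THF, −20 → 0 °C; transfer into cold 1 M HCl
Reagents that add atoms: vinylmagnesium bromide, C=C[Mg]Br
Why: Weinreb ketone synthesis; the chelated tetrahedral adduct prevents a second addition, and the inverse acidic quench keeps the released amine protonated so that it cannot add to the vinyl ketone.

Step 4
Reactants: 7 aryl vinyl ketone; 8 triisopropylsilyl trifluoromethanesulfonate
Product: 9 {[(1Z)-1-[4-(benzyloxy)-3-methoxyphenyl]buta-1,3-dien-2-yl]oxy}tri(propan-2-yl)silane
Conditions: iPr3SiOTf, Et3N, CH2Cl2, −78 → 0 °C
Reagents that add atoms: triisopropylsilyl trifluoromethanesulfonate, CC(C)[Si](OS(=O)(=O)C(F)(F)F)(C(C)C)C(C)C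
Why: Soft enolisation (O-silylation, then deprotonation at the benzylic carbon, the only enolisable site) gives the 2-silyloxydiene; the Z enol ether with the aryl group anti to the vinyl group is favoured by conjugation and allylic strain and is the only isomer that can reach the s-cis conformation needed in step 5.

Step 5
Reactants: 9 silyloxydiene; 10 dimethyl fumarate
Product: 11 dimethyl (1R,2R,3S)-3-[4-(benzyloxy)-3-methoxyphenyl]-4-{[tri(propan-2-yl)silyl]oxy}cyclohex-4-ene-1,2-dicarboxylate
Conditions: (R)-tetrahydro-1-(2-methylphenyl)-3,3-diphenyl-1H,3H-pyrrolo[1,2-c][1,3,2]oxazaborole / HN(SO2CF3)2 (20 mol %), CH2Cl2, −78 → −20 °C; Et3N quench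
Reagents that add atoms: dimethyl fumarate, COC(=O)/C=C/C(=O)OC
Why: Catalytic enantioselective Diels–Alder reaction under a cationic oxazaborolidinium Lewis acid; the E geometry of 10 is transferred suprafacially, so C2 and C3 are trans, and the catalyst-shielded fumarate is approached on its re,re face, which fixes their absolute configuration. The catalyst-bound ester should sit endo at C3, leaving the C2 ester exo and trans to the aryl group on the outside of the diene terminus, and the enol ether double bond emerges between C8a and C4a.

Step 6
Reactants: 11 cycloadduct diester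
Product: 12 [(1R,2S,3S)-3-[4-(benzyloxy)-3-methoxyphenyl]-4-{[tri(propan-2-yl)silyl]oxy}cyclohex-4-ene-1,2-diyl]dimethanol
Conditions: LiAlH4, THF, 0 °C; aq. KNaC4H4O6 work-up
Reagents that add atoms: none
Why: Hydride reduction of both esters; the hindered silyl enol ether offers no site for hydride and survives a non-acidic work-up, and no stereocentre is touched.

Step 7
Reactants: 12 diol; 2 benzyl bromide
Product: 13 {[(4R,5S,6S)-6-[4-(benzyloxy)-3-methoxyphenyl]-4,5-bis[(benzyloxy)methyl]cyclohex-1-en-1-yl]oxy}tri(propan-2-yl)silane
Conditions: NaH, BnBr, Bu4NI (cat.), THF–DMF, 0 °C → rt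
Reagents that add atoms: benzyl bromide, BrCc1ccccc1
Why: Williamson etherification of the two primary alkoxides, made fast by iodide catalysis; the three isopropyl groups should shield silicon from alkoxide attack, so the regiodefined enol ether is carried through.

Step 8
Reactants: 14 3,3-dimethoxybutan-2-one
Product: 15 3-methoxybut-3-en-2-one
Conditions: TsOH·H2O (cat.), neat, 140–150 °C, MeOH distilled off; then distillation
Reagents that add atoms: none
Why: Acid-catalysed loss of methanol from the ketal (ketal to enol ether cracking); elimination can only occur towards the methyl group, and removal of methanol drives it.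

Step 9
Reactants: 13 bis(benzyl ether) silyl enol ether; 15 3-methoxybut-3-en-2-one
Product: 18 (6R,7R,8S)-8-[4-(benzyloxy)-3-methoxyphenyl]-6,7-bis[(benzyloxy)methyl]-3-methoxy-4,4a,5,6,7,8-hexahydronaphthalen-2(3H)-one, via 1,5-diketone 16 (not isolated), via aldol ketol 17 (not isolated)
Conditions: 15 (2 equiv), TiCl4, CH2Cl2, −78 °C; aq. NaHCO3; crude 16, KOH, MeOH, 0 → 50 °C
Reagents that add atoms: 3-methoxybut-3-en-2-one, COC(=C)C(C)=O
Why: Mukaiyama–Michael addition followed by intramolecular aldol condensation, that is a Robinson annulation in its silyl enol ether form, the closest known type being such annulations with vinyl ketones that carry a heteroatom on the α-carbon. TiCl4 binds the carbonyl and methoxy oxygens of 15 in a five-membered chelate, which ties up the methoxy lone pair and makes the CH2 terminus electrophilic; C4a of 13 attacks it (C4a–C5), chloride removes the silyl group, and work-up protonates the titanium enolate to diketone 16 with the C8a carbonyl unveiled. In KOH/MeOH the methyl ketone enolate (C8) adds to the C8a carbonyl in a 6-(enolexo)-exo-trig aldol closure that forms the future ring A as ketol 17, and E1cB loss of water gives the conjugated enone 18; this last event is irreversible and drains the reversible side equilibria (retro-aldol, bridged ketol from the C1 enolate onto C7). The selectivity the step needs is C–C bond formation at C4a and not at the more acidic benzylic C1; it is secured by the position of the enol ether double bond, which the cycloaddition placed between C8a and C4a and which cannot migrate under aprotic Lewis acid conditions at −78 °C. The new centres at C4a and C6 form as mixtures and need no control, since both become sp2 in step 10. C1, α to the carbonyl in 16 and γ (and benzylic) to the enone carbonyl in 18, equilibrates in the basic stage to the isomer with the aryl group trans to the C2 substituent, in which all three ring-B substituents are equatorial, so substrate-based thermodynamic control sets or confirms this centre. The oxygen pattern of ring A is fixed here: the carbonyl of 15 becomes the C7 oxygen and its methoxyl sits on C6.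

Step 10
Reactants: 18 methoxy enone
Product: 22 (6R,7R,8S)-8-[4-(benzyloxy)-3-methoxyphenyl]-6,7-bis[(benzyloxy)methyl]-3-methoxy-5,6,7,8-tetrahydronaphthalen-2-ol, via selenide 19 (not isolated), via selenoxide 20 (not isolated), via dienone 21 (not isolated)
Conditions: LiN(iPr)2, THF, −78 °C; PhSeBr; then H2O2 (30 %), pyridine, CH2Cl2, 0 °C → rt
Reagents that add atoms: none
Why: α-Selenenylation of the kinetic cross-conjugated enolate at C6, then selenoxide syn-elimination towards C5–H, gives dienone 21, the keto tautomer of the phenol, which aromatises at once. No hydride-abstracting oxidant is used, so C1–H and the benzyl ethers are spared, and C1 is locked once ring A is aromatic.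

Step 11
Reactants: 22 tribenzylated phenol
Product: 23 (+)-isolariciresinol, (6R,7R,8S)-8-(4-hydroxy-3-methoxyphenyl)-6,7-bis(hydroxymethyl)-3-methoxy-5,6,7,8-tetrahydronaphthalen-2-ol
Conditions: H2 (1 atm), Pd/C (10 %), EtOAc–MeOH, rt
Reagents that add atoms: none
Why: Hydrogenolysis of the one aryl and two alkyl benzyl ethers; the C1 diarylmethine has no benzylic heteroatom bond and is not cleaved, and no stereocentre is affected.

## Compound list

1 | homovanillic acid, 2-(4-hydroxy-3-methoxyphenyl)acetic acid | COc1cc(CC(=O)O)ccc1O | starting material
2 | benzyl bromide | BrCc1ccccc1 | starting material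
3 | benzyl 2-[4-(benzyloxy)-3-methoxyphenyl]acetate | COc1cc(CC(=O)OCc2ccccc2)ccc1OCc1ccccc1 | intermediate
4 | N,O-dimethylhydroxylamine hydrochloride | CNOC.Cl | starting material
5 | 2-[4-(benzyloxy)-3-methoxyphenyl]-N-methoxy-N-methylacetamide | COc1cc(CC(=O)N(C)OC)ccc1OCc1ccccc1 | intermediate
6 | vinylmagnesium bromide | C=C[Mg]Br | starting material
7 | 1-[4-(benzyloxy)-3-methoxyphenyl]but-3-en-2-one | COc1cc(CC(=O)C=C)ccc1OCc1ccccc1 | intermediate
8 | triisopropylsilyl trifluoromethanesulfonate | CC(C)[Si](OS(=O)(=O)C(F)(F)F)(C(C)C)C(C)C | starting material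
9 | {[(1Z)-1-[4-(benzyloxy)-3-methoxyphenyl]buta-1,3-dien-2-yl]oxy}tri(propan-2-yl)silane | COc1cc(/C=C(/C=C)O[Si](C(C)C)(C(C)C)C(C)C)ccc1OCc1ccccc1 | intermediate
10 | dimethyl fumarate | COC(=O)/C=C/C(=O)OC | starting material
11 | dimethyl (1R,2R,3S)-3-[4-(benzyloxy)-3-methoxyphenyl]-4-{[tri(propan-2-yl)silyl]oxy}cyclohex-4-ene-1,2-dicarboxylate (all-trans) | COc1cc([C@H]2C(O[Si](C(C)C)(C(C)C)C(C)C)=CC[C@@H](C(=O)OC)[C@@H]2C(=O)OC)ccc1OCc1ccccc1 | intermediate
12 | [(1R,2S,3S)-3-[4-(benzyloxy)-3-methoxyphenyl]-4-{[tri(propan-2-yl)silyl]oxy}cyclohex-4-ene-1,2-diyl]dimethanol | COc1cc([C@H]2C(O[Si](C(C)C)(C(C)C)C(C)C)=CC[C@@H](CO)[C@@H]2CO)ccc1OCc1ccccc1 | intermediate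
13 | {[(4R,5S,6S)-6-[4-(benzyloxy)-3-methoxyphenyl]-4,5-bis[(benzyloxy)methyl]cyclohex-1-en-1-yl]oxy}tri(propan-2-yl)silane | COc1cc([C@H]2C(O[Si](C(C)C)(C(C)C)C(C)C)=CC[C@@H](COCc3ccccc3)[C@@H]2COCc2ccccc2)ccc1OCc1ccccc1 | intermediate
14 | 3,3-dimethoxybutan-2-one | CC(=O)C(C)(OC)OC | starting material
15 | 3-methoxybut-3-en-2-one | COC(=C)C(C)=O | intermediate
16 | (2S,3S,4R)-2-[4-(benzyloxy)-3-methoxyphenyl]-3,4-bis[(benzyloxy)methyl]-6-(2-methoxy-3-oxobutyl)cyclohexan-1-one (not isolated; C6 and the side-chain methoxy carbon as mixtures) | COc1cc([C@H]2C(=O)C(CC(OC)C(C)=O)C[C@@H](COCc3ccccc3)[C@@H]2COCc2ccccc2)ccc1OCc1ccccc1 | intermediate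
17 | (6R,7S,8S)-8-[4-(benzyloxy)-3-methoxyphenyl]-6,7-bis[(benzyloxy)methyl]-8a-hydroxy-3-methoxyoctahydronaphthalen-2(1H)-one (not isolated; C3, C4a, C8a as mixtures) | COc1cc([C@H]2C3(O)CC(=O)C(OC)CC3C[C@@H](COCc3ccccc3)[C@@H]2COCc2ccccc2)ccc1OCc1ccccc1 | intermediate
18 | (6R,7R,8S)-8-[4-(benzyloxy)-3-methoxyphenyl]-6,7-bis[(benzyloxy)methyl]-3-methoxy-4,4a,5,6,7,8-hexahydronaphthalen-2(3H)-one (C3 and C4a as mixtures) | COc1cc([C@H]2C3=CC(=O)C(OC)CC3C[C@@H](COCc3ccccc3)[C@@H]2COCc2ccccc2)ccc1OCc1ccccc1 | intermediate
19 | (6R,7R,8S)-8-[4-(benzyloxy)-3-methoxyphenyl]-6,7-bis[(benzyloxy)methyl]-3-methoxy-3-(phenylselanyl)-4,4a,5,6,7,8-hexahydronaphthalen-2(3H)-one (not isolated) | COc1cc([C@H]2C3=CC(=O)C(OC)([Se]c4ccccc4)CC3C[C@@H](COCc3ccccc3)[C@@H]2COCc2ccccc2)ccc1OCc1ccccc1 | intermediate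
20 | the Se-oxide of 19, 3-(benzeneseleninyl) compound (not isolated) | COc1cc([C@H]2C3=CC(=O)C(OC)([Se](=O)c4ccccc4)CC3C[C@@H](COCc3ccccc3)[C@@H]2COCc2ccccc2)ccc1OCc1ccccc1 | intermediate
21 | (6R,7R,8S)-8-[4-(benzyloxy)-3-methoxyphenyl]-6,7-bis[(benzyloxy)methyl]-3-methoxy-5,6,7,8-tetrahydronaphthalen-2(4aH)-one (not isolated) | COc1cc([C@H]2C3=CC(=O)C(OC)=CC3C[C@@H](COCc3ccccc3)[C@@H]2COCc2ccccc2)ccc1OCc1ccccc1 | intermediate
22 | (6R,7R,8S)-8-[4-(benzyloxy)-3-methoxyphenyl]-6,7-bis[(benzyloxy)methyl]-3-methoxy-5,6,7,8-tetrahydronaphthalen-2-ol | COc1cc([C@H]2c3cc(O)c(OC)cc3C[C@@H](COCc3ccccc3)[C@@H]2COCc2ccccc2)ccc1OCc1ccccc1 | intermediate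
23 | (+)-isolariciresinol, (6R,7R,8S)-8-(4-hydroxy-3-methoxyphenyl)-6,7-bis(hydroxymethyl)-3-methoxy-5,6,7,8-tetrahydronaphthalen-2-ol | COc1cc([C@H]2c3cc(O)c(OC)cc3C[C@@H](CO)[C@@H]2CO)ccc1O | target

## Step count and least certain steps

Total step count: 11. Longest linear sequence: 10 steps (steps 1–7, 9, 10 and 11 from 1); step 8 is a one-step branch that supplies 15.

Step 9 (key step). The most likely failure is that conjugate addition does not take place. The methoxyl on the α-carbon of 15 pushes electron density onto the CH2 group that must accept the nucleophile, so the acceptor may be too weak for the hindered silyl enol ether. On long exposure to the Lewis acid 15 may oligomerise through its enol ether function, and 13 may lose silicon to adventitious acid, which erases the regiochemical information. In the basic stage, reversible closure of the C1 enolate onto C7 may slow the condensation. The fallback uses known chemistry and sets out from 13. A Mukaiyama–Michael addition to but-3-en-2-one (TiCl4, CH2Cl2, −78 °C), which has no donor on its α-carbon, should give the 1,5-diketone (2S,3S,4R)-2-[4-(benzyloxy)-3-methoxyphenyl]-3,4-bis[(benzyloxy)methyl]-6-(3-oxobutyl)cyclohexan-1-one F1. KOH in MeOH closes and dehydrates it to the enone (6R,7R,8S)-8-[4-(benzyloxy)-3-methoxyphenyl]-6,7-bis[(benzyloxy)methyl]-4,4a,5,6,7,8-hexahydronaphthalen-2(3H)-one F2. LiN(iPr)2 (kinetic enolate at C6) followed by 3-phenyl-2-(phenylsulfonyl)oxaziridine gives the 3-hydroxy enone F3, and MeI with Ag2O methylates the hydroxyl, which returns the route to 18. The cost is three more steps; the ring-A regiochemistry is still dictated by the carbonyl position.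

Step 5. Enantioselectivity may be eroded by an uncatalysed or proton-catalysed background reaction, and the strongly acidic catalyst may protodesilylate 9. Incomplete endo/exo control would be harmless, since C1 is corrected in step 9. The fallback replaces catalyst control by auxiliary control. From 9, cycloaddition with di-(+)-menthyl fumarate promoted by Et2AlCl (toluene, −78 → −40 °C) should give the bis[(1S,2R,5S)-menthyl] ester analogue of the cycloadduct F4. LiAlH4 reduces F4 to 12, where the route is rejoined. If the (+)-auxiliary shields the wrong face, the fumarate of (−)-menthol is used.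

Step 7. The C9 alkoxide may attack silicon through a seven-membered transition state, or a second alkoxide may do so intermolecularly. The enolate released would then be benzylated, and the regiodefined enol ether would be lost. The fallback omits steps 6 and 7 and sets out from 11. The conditions of step 9, with NaOMe in MeOH as base (under which the trans-diequatorial diester is the stable epimer), should lead via the diketone diester dimethyl (1R,2R,3S)-3-[4-(benzyloxy)-3-methoxyphenyl]-5-(2-methoxy-3-oxobutyl)-4-oxocyclohexane-1,2-dicarboxylate F5 to the enone diester dimethyl (1S,2R,3R)-1-[4-(benzyloxy)-3-methoxyphenyl]-6-methoxy-7-oxo-1,2,3,4,4a,5,6,7-octahydronaphthalene-2,3-dicarboxylate F6. Aerobic dehydrogenation with Pd(O2CCF3)2, 2-(dimethylamino)pyridine and TsOH in DMSO under O2, which keeps strong base away from the esters, gives the phenol diester dimethyl (1S,2R,3R)-1-[4-(benzyloxy)-3-methoxyphenyl]-7-hydroxy-6-methoxy-1,2,3,4-tetrahydronaphthalene-2,3-dicarboxylate F7. LiAlH4 reduces both esters to 4'-O-benzylisolariciresinol F8, and hydrogenolysis over Pd/C rejoins the route at 23.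

Step 10. Deprotonation may occur at the γ positions (C1, C4a) instead of the hindered, methoxy-bearing C6, so that selenium ends at a carbon from which syn-elimination cannot aromatise ring A. The peroxide and the seleninic acid formed may also oxidise the electron-rich phenol as it appears. The fallback avoids both the enolate and the peroxide. From 18, catalytic dehydrogenation by divalent palladium (Pd(O2CCF3)2 5 mol %, 2-(dimethylamino)pyridine, TsOH, O2 1 atm, DMSO, 80 °C) should give 22 directly through 21; no new compound is made.

## Further compounds

F1 | step 9 | (2S,3S,4R)-2-[4-(benzyloxy)-3-methoxyphenyl]-3,4-bis[(benzyloxy)methyl]-6-(3-oxobutyl)cyclohexan-1-one | COc1cc([C@H]2C(=O)C(CCC(C)=O)C[C@@H](COCc3ccccc3)[C@@H]2COCc2ccccc2)ccc1OCc1ccccc1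
F2 | step 9 | (6R,7R,8S)-8-[4-(benzyloxy)-3-methoxyphenyl]-6,7-bis[(benzyloxy)methyl]-4,4a,5,6,7,8-hexahydronaphthalen-2(3H)-one | COc1cc([C@H]2C3=CC(=O)CCC3C[C@@H](COCc3ccccc3)[C@@H]2COCc2ccccc2)ccc1OCc1ccccc1
F3 | step 9 | (6R,7R,8S)-8-[4-(benzyloxy)-3-methoxyphenyl]-6,7-bis[(benzyloxy)methyl]-3-hydroxy-4,4a,5,6,7,8-hexahydronaphthalen-2(3H)-one | COc1cc([C@H]2C3=CC(=O)C(O)CC3C[C@@H](COCc3ccccc3)[C@@H]2COCc2ccccc2)ccc1OCc1ccccc1
F4 | step 5 | bis[(1S,2R,5S)-5-methyl-2-(propan-2-yl)cyclohexyl] (1R,2R,3S)-3-[4-(benzyloxy)-3-methoxyphenyl]-4-{[tri(propan-2-yl)silyl]oxy}cyclohex-4-ene-1,2-dicarboxylate | COc1cc([C@H]2C(O[Si](C(C)C)(C(C)C)C(C)C)=CC[C@@H](C(=O)O[C@H]3C[C@@H](C)CC[C@@H]3C(C)C)[C@@H]2C(=O)O[C@H]2C[C@@H](C)CC[C@@H]2C(C)C)ccc1OCc1ccccc1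
F5 | step 7 | dimethyl (1R,2R,3S)-3-[4-(benzyloxy)-3-methoxyphenyl]-5-(2-methoxy-3-oxobutyl)-4-oxocyclohexane-1,2-dicarboxylate | COc1cc([C@H]2C(=O)C(CC(OC)C(C)=O)C[C@@H](C(=O)OC)[C@@H]2C(=O)OC)ccc1OCc1ccccc1
F6 | step 7 | dimethyl (1S,2R,3R)-1-[4-(benzyloxy)-3-methoxyphenyl]-6-methoxy-7-oxo-1,2,3,4,4a,5,6,7-octahydronaphthalene-2,3-dicarboxylate | COc1cc([C@H]2C3=CC(=O)C(OC)CC3C[C@@H](C(=O)OC)[C@@H]2C(=O)OC)ccc1OCc1ccccc1
F7 | step 7 | dimethyl (1S,2R,3R)-1-[4-(benzyloxy)-3-methoxyphenyl]-7-hydroxy-6-methoxy-1,2,3,4-tetrahydronaphthalene-2,3-dicarboxylate | COc1cc([C@H]2c3cc(O)c(OC)cc3C[C@@H](C(=O)OC)[C@@H]2C(=O)OC)ccc1OCc1ccccc1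
F8 | step 7 | 4'-O-benzylisolariciresinol, (6R,7R,8S)-8-[4-(benzyloxy)-3-methoxyphenyl]-6,7-bis(hydroxymethyl)-3-methoxy-5,6,7,8-tetrahydronaphthalen-2-ol | COc1cc([C@H]2c3cc(O)c(OC)cc3C[C@@H](CO)[C@@H]2CO)ccc1OCc1ccccc1
F0 | step 10 | none | none
A1 | alternative 1 | 8-phenylmenthyl (E)-3-[4-(benzyloxy)-3-methoxyphenyl]allyl 2-[4-(benzyloxy)-3-methoxybenzyl]malonate (the structures of A1 and A2 do not show the hand of the auxiliary) | COc1cc(/C=C/COC(=O)C(Cc2ccc(OCc3ccccc3)c(OC)c2)C(=O)OC2CC(C)CCC2C(C)(C)c2ccccc2)ccc1OCc1ccccc1
A2 | alternative 1 | cis-fused aryltetralin γ-lactone with the 8-phenylmenthyl ester on C3 | COc1cc([C@H]2c3cc(OCc4ccccc4)c(OC)cc3C[C@](C(=O)OC7CC(C)CCC7C(C)(C)c7ccccc7)(C(=O)O6)[C@@H]2C6)ccc1OCc1ccccc1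
A3 | alternative 2 | (1S)-7-(benzyloxy)-1-[4-(benzyloxy)-3-methoxyphenyl]-6-methoxy-1,4-dihydronaphthalene | COc1cc([C@H]2c3cc(OCc4ccccc4)c(OC)cc3CC=C2)ccc1OCc1ccccc1
A4 | alternative 2 | dichloroketene | ClC(Cl)=C=O
A5 | alternative 2 | cis-fused 2,2-dichlorocyclobutanone on the C2–C3 bond of the 1-aryltetralin | COc1cc([C@H]2c3cc(OCc4ccccc4)c(OC)cc3C[C@H]5[C@@H]2C(=O)C5(Cl)Cl)ccc1OCc1ccccc1
A6 | alternative 3 | (4R)-4-{4-(benzyloxy)-2-[[4-(benzyloxy)-3-methoxyphenyl](hydroxy)methyl]-5-methoxybenzyl}oxolan-2-ol | COc1cc(C(O)c2cc(OCc3ccccc3)c(OC)cc2C[C@H]2COC(O)C2)ccc1OCc1ccccc1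
A7 | alternative 3 | tetralin-fused lactol, di-O-benzylisolariciresinol at the C9 aldehyde oxidation level | COc1cc([C@H]2c3cc(OCc4ccccc4)c(OC)cc3C[C@@H](CO5)[C@@H]2C5O)ccc1OCc1ccccc1
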